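Z stands between L and a further product: in the red run it rises, then falls.

| flask | L | J | remark | time |
|---|---|---|---|---|
| green | 10 mM | 8 mM | run made earlier |  |
| red | 10 mM | 18 mM | run made earlier |  |
| violet | 5 mM | 12 mM | run made earlier |  |
| flask | 10 mM | 12.0 mM |  | 50 min |

| run | time / min | Z / % | Q / % | L / % |
|---|---|---|---|---|
| green | 0.500 | 20.0 | 11.9 | 63.3 |
| green | 1.33 | 25.0 | 15.4 | 48.1 |
| green | 3.00 | 26.0 | 12.0 | 44.7 |
| green | 8.00 | 26.2 | 4.4 | 45.9 |
| green | 20.0 | 28.1 | 0.5 | 47.4 |
| green | 50.0 | 27.6 | 0 | 47.7 |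
| red | 0.500 | 25.5 | 20.7 | 34.8 |
| red | 1.33 | 19.0 | 20.9 | 18.1 |
| red | 3.00 | 15.1 | 12.9 | 15.5 |
| red | 8.00 | 10.0 | 1.3 | 12.2 |
| red | 20.0 | 11.7 | 0.4 | 11.2 |
| red | 50.0 | 9.3 | 0 | 10.4 |
| violet | 0.500 | 25.3 | 19.8 | 43.2 |
| violet | 1.50 | 19.7 | 23.8 | 17.6 |
| violet | 5.00 | 8.9 | 12.9 | 9.1 |
| violet | 15.0 | 4.0 | 1.2 | 4.7 |
| violet | 50.0 | 1.8 | 0 | 2.2 |

(scatter of a reading: 0.5 percentage points)

- the analysis behind the earlier runs scatters by 0.5 percentage points, standard deviation

1. the moment within 50 min at which there is most Z
2. the amount of Z, in percent of the L charged, at that time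

Suppose that making Z from L and using Z are both first order in J. The ratio of the two rates then loses both J and time, so Z stops growing at one value of Z/L. Call this value ρ, a selectivity factor. The runs bracket it. Green holds Z/L at 0.579 at 50.0 min with no fall in Z, while red stands at 0.733 at 0.500 min and Z drops afterwards. The midpoint, ρ = 0.656, is the reckoned ratio of Z to L at the top of Z.

The highest readings of Z in red and violet average 25.4%, so L at the top of Z in the flask is reckoned at about 38.7%. That costs the flask at least 6.13 mM of J, less than its charge of 12.0 mM. But this bound is also less than green's charge of 8 mM, and green ends below ρ, so the bound does not show that the flask reaches ρ; the reckoning assumes it.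

One number is not enough, however. It holds no clock, and green's Z ends higher than that average while its Q falls from 15.4% to 0%. For the time, violet, with the same J charge, crosses that L between 0.500 min and 1.50 min, and this reckoning stops at that window, wider than the forecast's 0.7 min with 26% of Z, of which it says “I expect a peak of about 26% near 0.7 min”.

The flask peaks at 1.00 min with 25.4% of Z, when L stands at 36.1% and 28.7% of the J charge remains.

    L + J ⇌ Q + X (K = 1.40, k = 0.990 /M/s)
    L + J → Z + X (k = 1.90 /M/s)
    J + Q → G + X (k = 0.0240 /M/s)
    J + Z → G + X (k = 2.70 /M/s)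
    J → E (k = 6.40 × 10⁻⁴ /s)

Z/L at that peak is 0.704, against ρ of 0.656. The neighbour charged with 7.2 mM of J ends with Z/L at 0.535, less than ρ, and its highest Z is 27.6%.

The data were generated by integration for substances that don't exist; scatter was added.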